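## Retrosynthetic overview
1. Ring B (ten-membered carbocycle) is closed last at C6–C7. An α-(bromomethyl)butenolide adds as its allylchromium to a (Z)-enal, which also unveils the α-methylene lactone. C7 and C6 are relayed from C8.
2. Ring A (butenolide) is closed first, at C7=C11, by ring-closing metathesis of a 2-(bromomethyl)acrylate of a 1-alken-3-ol.
3. Key disconnection: the C8–O bond of that ester, which leads back to a (Z)-allylic trichloroacetimidate and 2-(bromomethyl)acrylic acid. This enantioselective SN2′ esterification is the only source of absolute configuration.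
4. Second C–O disconnection: the C15–O ester. It comes from the side-chain acid chloride and a magnesium alkoxide built in one flask from homoprenyl bromide, propargyl alcohol and DMF. This is the new step, and it fixes the C4=C5 geometry.
5. C8–C9 comes from an allylic bromide (SeO2 oxidation of the prenyl end) and propargyl alcohol. The side chain comes from the Baylis–Hillman adduct of tert-butyl acrylate and acetaldehyde.

Numbering: the germacrane numbering of the target (C1–C15, lactone C12–O–C8) is used for all chain intermediates.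

Assumption: the (Sp,R) antipode of the palladacycle gives the 8S ester, by analogy with simple (Z)-alk-2-enyl imidates. If the sense is opposite, the (Rp,S) antipode is used.

## Route

Step 1
Reactants: 1 tert-butyl acrylate; 2 acetaldehyde
Product: 3 tert-butyl 3-hydroxy-2-methylidenebutanoate (racemic)
Conditions: DABCO (30 mol %), 1,4-dioxane–H2O 1:1, rt, 48 h
Reagents that add atoms: none
Why: Morita–Baylis–Hillman reaction, in which DABCO adds to the acrylate and the enolate attacks acetaldehyde; the racemic carbinol centre is erased in step 2.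

Step 2
Reactants: 3 tert-butyl 3-hydroxy-2-methylidenebutanoate
Product: 5 tert-butyl (2E)-2-(acetoxymethyl)but-2-enoate, via secondary acetate 4 (not isolated)
Conditions: Ac2O, Et3N, DMAP (5 mol %), THF, 0 °C to rt; then DABCO (20 mol %), 65 °C
Reagents that add atoms: acetic anhydride CC(=O)OC(C)=O
Why: O-acetylation followed by DABCO-catalysed isomerisation of the Baylis–Hillman acetate (SN2′ then SN2) drains 4 into the conjugated primary acetate, and A(1,3) strain places the methyl group trans to the ester (E).

Step 3
Reactants: 6 5-bromo-2-methylpent-2-ene; 7 prop-2-yn-1-ol; 5 tert-butyl (2E)-2-(acetoxymethyl)but-2-enoate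
Product: 12 (2Z)-2-(4-methylpent-3-en-1-yl)-4-oxobut-2-en-1-yl (2E)-2-(acetoxymethyl)but-2-enoate, via Grignard reagent 8 (not isolated), via vinylmagnesium chelate 9 (not isolated), via amino alkoxide 10 (not isolated), via acid chloride 11 (not isolated)
Conditions: flask 1: 6, Mg, THF, 35 °C (8); 7, EtMgBr (1.0 equiv), THF, 0 °C, then 8 (1.3 equiv), CuI (10 mol %), 0 °C to rt, 12 h (9); DMF (2 equiv), −20 °C, 1 h (10). Flask 2: 5, SOCl2, rt, then evaporation (11). 11 (1.1 equiv) in THF added to flask 1 at −40 °C, then to 0 °C; poured into cold 10 % aqueous citric acid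
Reagents that add atoms: N,N-dimethylformamide CN(C)C=O (C6 with its H and O); only in intermediates 8–11: magnesium [Mg], ethylmagnesium bromide CC[Mg]Br, thionyl chloride O=S(Cl)Cl
Why: Proposed new method: CuI-catalysed anti-carbomagnesiation of the propargylic alkoxide puts C3 on C4 and magnesium on C5 cis to C15–O (five-membered chelate 9); DMF then gives the α-amino alkoxide 10, which does not collapse before water is added and so masks C6 as a hindered, poorly nucleophilic alkoxide; acid chloride 11 therefore acylates only the primary C15–OMgBr, and the acidic quench frees a (Z)-γ-acyloxy enal that can no longer close to the lactol or aromatise to the furan; the closest known reaction types are the carbomagnesiation/DMF route to 3-substituted furans and the in situ protection of aldehydes as α-amino alkoxides, whereas interception of the alkoxide by C–O acylation before hydrolysis has not been described.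

Step 4
Reactants: 12 (Z)-γ-acyloxy enal
Product: 13 (2Z)-2-[(3E)-5-hydroxy-4-methylpent-3-en-1-yl]-4-oxobut-2-en-1-yl (2E)-2-(acetoxymethyl)but-2-enoate
Conditions: SeO2 (30 mol %), t-BuOOH (5.5 M in decane, 2.5 equiv), CH2Cl2, 0 °C to rt
Reagents that add atoms: tert-butyl hydroperoxide CC(C)(C)OO (oxygen relayed by SeO2)
Why: Riley allylic oxidation (ene reaction then [2,3]-shift) attacks only the electron-rich prenyl alkene and gives the (E)-allylic alcohol at C9, because the other two alkenes are deactivated by carbonyl groups.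

Step 5
Reactants: 13 C9 allylic alcohol
Product: 14 (2Z)-2-[(3E)-5-bromo-4-methylpent-3-en-1-yl]-4-oxobut-2-en-1-yl (2E)-2-(acetoxymethyl)but-2-enoate
Conditions: NBS, Me2S, CH2Cl2, −30 to 0 °C
Reagents that add atoms: N-bromosuccinimide O=C1CCC(=O)N1Br
Why: Corey–Kim-type bromination, in which bromide displaces the alkoxysulfonium salt by SN2 under neutral conditions, so both alkene geometries, the enal and the esters are kept.

Step 6
Reactants: 14 C9 allylic bromide; 7 prop-2-yn-1-ol
Product: 15 (2Z)-2-[(3E)-8-hydroxy-4-methyloct-3-en-6-yn-1-yl]-4-oxobut-2-en-1-yl (2E)-2-(acetoxymethyl)but-2-enoate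
Conditions: 7 (1.5 equiv), CuI (20 mol %), NaI (20 mol %), K2CO3, DMF, rt
Reagents that add atoms: none
Why: Copper-acetylide SN2 alkylation of a primary allylic bromide (skipped-enyne synthesis) forms C8–C9 with carbonate as the only base and does not touch the esters or the enal.

Step 7
Reactants: 15 skipped enynol
Product: 16 (2Z)-2-[(3E,6Z)-8-hydroxy-4-methylocta-3,6-dien-1-yl]-4-oxobut-2-en-1-yl (2E)-2-(acetoxymethyl)but-2-enoate
Conditions: H2 (1 atm), Pd/CaCO3 poisoned with Pb(OAc)2 (Lindlar catalyst), quinoline, EtOAc, rt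
Reagents that add atoms: none
Why: Lindlar semihydrogenation adds H2 syn to the alkyne only and gives the (Z)-allylic alcohol that the next step requires.

Step 8
Reactants: 16 (Z)-allylic alcohol; 17 2-(bromomethyl)acrylic acid
Product: 19 (2Z)-2-[(3E,6S)-6-{[2-(bromomethyl)prop-2-enoyl]oxy}-4-methylocta-3,7-dien-1-yl]-4-oxobut-2-en-1-yl (2E)-2-(acetoxymethyl)but-2-enoate, via trichloroacetimidate 18 (not isolated)
Conditions: Cl3CCN, DBU (5 mol %), CH2Cl2, 0 °C; then 17 (3 equiv), (Sp,R)-di-μ-acetatobis[(η5-2-(4-isopropyl-4,5-dihydrooxazol-2-yl)cyclopentadienyl-1-C,3′-N)(η4-tetraphenylcyclobutadiene)cobalt]dipalladium, [Pd(OAc){(C5H3(C6H10NO))Co(C4Ph4)}]2 (2 mol %), CH2Cl2, 23 °C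
Reagents that add atoms: trichloroacetonitrile N#CC(Cl)(Cl)Cl (only in intermediate 18)
Why: Overman-type asymmetric allylic esterification, in which the imidate nitrogen ties the chiral divalent-palladium catalyst to the C7=C8 alkene only, the acid attacks C8 anti to palladium and deoxypalladation expels trichloroacetamide; this forms the C8–O bond with S configuration, and the C–Br bond of 17 survives because palladium never leaves the divalent state.

Step 9
Reactants: 19 (8S)-allylic 2-(bromomethyl)acrylate
Product: 20 (2Z)-2-{(3E)-5-[(2S)-4-(bromomethyl)-5-oxo-2,5-dihydrofuran-2-yl]-4-methylpent-3-en-1-yl}-4-oxobut-2-en-1-yl (2E)-2-(acetoxymethyl)but-2-enoate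
Conditions: second-generation Hoveyda–Grubbs catalyst RuCl2(SIMes)(=CH-C6H4-2-OiPr) (5 mol %), CH2Cl2, 0.005 M, 40 °C
Reagents that add atoms: none
Why: Ring-closing metathesis between the only monosubstituted alkene and the acrylate alkene closes ring A with loss of ethylene, while the trisubstituted alkenes are inert and C8 is untouched.

Step 10
Reactants: 20 α-(bromomethyl)butenolide enal
Product: 22 (1(10)E,4Z,6R,7S,8S)-15-{[(2E)-2-(acetoxymethyl)but-2-enoyl]oxy}-6-hydroxygermacra-1(10),4,11(13)-trien-12,8-olide, via allylchromium species 21 (not isolated)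
Conditions: CrCl2 (8 equiv), DMF–THF 1:1, 20 added over 12 h to 0.002 M, 25 °C; H2O
Reagents that add atoms: chromium dichloride Cl[Cr]Cl (only in intermediate 21)
Why: Intramolecular Nozaki–Hiyama–Kishi-type allylation, in which allylchromium 21 attacks the aldehyde through C7 in a chair transition state on the butenolide face opposite C9 (7,8-trans, 7S) and the ring-locked E-type allyl geometry gives the 6,7-anti relationship (6R); this closes ring B and unveils the α-methylene lactone.

## Compound list
1 | tert-butyl acrylate | C=CC(=O)OC(C)(C)C | starting material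
2 | acetaldehyde | CC=O | starting material
3 | tert-butyl 3-hydroxy-2-methylidenebutanoate (racemic) | CC(O)C(=C)C(=O)OC(C)(C)C | intermediate
4 | tert-butyl 3-acetoxy-2-methylidenebutanoate (racemic) | CC(OC(C)=O)C(=C)C(=O)OC(C)(C)C | intermediate
5 | tert-butyl (2E)-2-(acetoxymethyl)but-2-enoate | CC(C)(C)OC(=O)/C(=C/C)COC(C)=O | intermediate
6 | 5-bromo-2-methylpent-2-ene | CC(C)=CCCBr | starting material
7 | prop-2-yn-1-ol | C#CCO | starting material
8 | (4-methylpent-3-en-1-yl)magnesium bromide | CC(C)=CCC[Mg]Br | intermediate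
9 | bromomagnesium (2Z)-3-(bromomagnesio)-2-(4-methylpent-3-en-1-yl)prop-2-en-1-olate (Mg on C5 cis to C15–O) | CC(C)=CCC/C(CO[Mg]Br)=C/[Mg]Br | intermediate
10 | bis(bromomagnesium) salt of (2Z)-4-(dimethylamino)-2-(4-methylpent-3-en-1-yl)but-2-ene-1,4-diol | CC(C)=CCC/C(CO[Mg]Br)=C/C(O[Mg]Br)N(C)C | intermediate
11 | (2E)-2-(acetoxymethyl)but-2-enoyl chloride | O=C(Cl)/C(=C/C)COC(C)=O | intermediate
12 | (Z)-γ-acyloxy enal (C6 aldehyde, C15 side-chain ester, prenyl end) | CC(C)=CCC/C(COC(=O)/C(=C/C)COC(C)=O)=C/C=O | intermediate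
13 | C9 (E)-allylic alcohol | OC/C(C)=C/CC/C(COC(=O)/C(=C/C)COC(C)=O)=C/C=O | intermediate
14 | C9 (E)-allylic bromide | BrC/C(C)=C/CC/C(COC(=O)/C(=C/C)COC(C)=O)=C/C=O | intermediate
15 | skipped enynol (C7≡C8) | OCC#CC/C(C)=C/CC/C(COC(=O)/C(=C/C)COC(C)=O)=C/C=O | intermediate
16 | (7Z)-allylic alcohol | OC/C=C\C/C(C)=C/CC/C(COC(=O)/C(=C/C)COC(C)=O)=C/C=O | intermediate
17 | 2-(bromomethyl)acrylic acid | C=C(CBr)C(=O)O | starting material
18 | trichloroacetimidate of 16 | N=C(OC/C=C\C/C(C)=C/CC/C(COC(=O)/C(=C/C)COC(C)=O)=C/C=O)C(Cl)(Cl)Cl | intermediate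
19 | (8S)-allylic 2-(bromomethyl)acrylate | C=C[C@H](C/C(C)=C/CC/C(COC(=O)/C(=C/C)COC(C)=O)=C/C=O)OC(=O)C(=C)CBr | intermediate
20 | (8S)-α-(bromomethyl)butenolide enal | O=C1O[C@@H](C/C(C)=C/CC/C(COC(=O)/C(=C/C)COC(C)=O)=C/C=O)C=C1CBr | intermediate
21 | allylchromium dichloride derived from 20 | O=C1O[C@@H](C/C(C)=C/CC/C(COC(=O)/C(=C/C)COC(C)=O)=C/C=O)C=C1C[Cr](Cl)Cl | intermediate
22 | CNP0184624.1 | C=C1C(=O)O[C@H]2C/C(C)=C/CC/C(COC(=O)/C(=C/C)COC(C)=O)=C/[C@@H](O)[C@H]12 | target

## Step count
Total step count: 10.

Longest linear sequence: 10 steps (1/2 → 3 → 5 → 12 → 13 → 14 → 15 → 16 → 19 → 20 → 22). Counted from 6 or 7 it is 8 steps.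

## Three steps most likely to fail

**Step 3 (the new step).**
- Risk: the acid chloride may also acylate the amino alkoxide, or 10 may collapse early. Unacylated material then ends as the lactol and the 3-substituted furan.
- Risk: liberated dimethylamine could attack the enal or the allylic acetate if the quench is not acidic.
- Fallback (known chemistry only), which sets out from vinylmagnesium chelate 9 and comes back at 12: 9 is quenched with CO2 and worked up with dilute acid, which gives 4-(4-methylpent-3-en-1-yl)furan-2(5H)-one F1. Me(MeO)NH·HCl with AlMe3 in CH2Cl2 opens the lactone to (2Z)-4-hydroxy-N-methoxy-N-methyl-3-(4-methylpent-3-en-1-yl)but-2-enamide F2. This is acylated at once with acid chloride 11 and pyridine to the Weinreb amide ester F3. Cp2Zr(H)Cl in THF reduces only the amide, and hydrolysis gives 12.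

**Step 8.**
- Risk: acid 17 is itself an alkylating agent and a Michael acceptor, and the skipped-diene imidate may react slowly. Both would cost yield or enantiomeric excess.
- Fallback, which sets out from 16 and comes back at 19: Sharpless asymmetric epoxidation (Ti(OiPr)4, D-(−)-diethyl tartrate, t-BuOOH, 4 Å sieves, CH2Cl2, −20 °C) gives the (7R,8S)-cis-epoxy alcohol F4. I2, PPh3 and imidazole give the epoxy iodide F5. Zn dust in EtOH opens it reductively to the (8S)-1-alken-3-ol F6, with the C8–O bond untouched. DIC and DMAP (5 mol %) in CH2Cl2 at 0 °C join F6 and 17 to give 19.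

**Step 10.**
- Risk: oligomerisation, a cis-fused or C6-epimeric ring, or attack of the C6 chromium alkoxide on C12, which would translactonise to the 6,12-olide.
- Fallback, which sets out from 20 and comes back at 22: B2pin2 with Pd2(dba)3 in toluene gives the α-(pinacolborylmethyl)butenolide enal F7, an isolable 2-alkoxycarbonyl allylboronate. Zerovalent palladium inserts into the C–Br bond much faster than into the allylic esters. Sc(OTf)3 (10 mol %) in toluene at 0.002 M then triggers a closed six-membered allylboration through C7, with the same trans/anti stereochemical model and no basic metal alkoxide. Aqueous work-up gives 22.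

## Further compounds
F1 | step 3 | 4-(4-methylpent-3-en-1-yl)furan-2(5H)-one | CC(C)=CCCC1=CC(=O)OC1
F2 | step 3 | (2Z)-4-hydroxy-N-methoxy-N-methyl-3-(4-methylpent-3-en-1-yl)but-2-enamide | CC(C)=CCC/C(CO)=C/C(=O)N(C)OC
F3 | step 3 | Weinreb amide ester (C6 Weinreb amide, C15 side-chain ester) | CC(C)=CCC/C(COC(=O)/C(=C/C)COC(C)=O)=C/C(=O)N(C)OC
F4 | step 8 | (7R,8S)-cis-epoxy alcohol | OC[C@H]1O[C@H]1C/C(C)=C/CC/C(COC(=O)/C(=C/C)COC(C)=O)=C/C=O
F5 | step 8 | epoxy iodide | IC[C@H]1O[C@H]1C/C(C)=C/CC/C(COC(=O)/C(=C/C)COC(C)=O)=C/C=O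
F6 | step 8 | (8S)-1-alken-3-ol | C=C[C@@H](O)C/C(C)=C/CC/C(COC(=O)/C(=C/C)COC(C)=O)=C/C=O
F7 | step 10 | α-(pinacolborylmethyl)butenolide enal | O=C1O[C@@H](C/C(C)=C/CC/C(COC(=O)/C(=C/C)COC(C)=O)=C/C=O)C=C1CB1OC(C)(C)C(C)(C)O1
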